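**Retrosynthetic overview**

1. Feature: the O-methyl tetronate ring O1–C2(=O)–C3(Me)=C4(OMe)–C5(=C6) is, atom for atom, a 4-hydroxy-3-methoxy-2-methylcyclobut-2-enone (the squarate four-carbon ring) whose carbinol carbon is C5 and whose hydroxyl oxygen is O1 (lactone numbering; chain C6–C18 runs to the furan).
2. Last disconnections: O-demethylation, then the C10–C11 bond by B-alkyl Suzuki coupling of ylidene tetronate 12 (terminal alkene C9=C10) with the E alkenyl iodide 27 of the furyl arm.
3. The lactone ring of 12 comes from Pb(OAc)4 oxidative four-to-five ring expansion of cyclobutenol 10 (C2–C5 broken, O1–C2 and C5=C6 made). 10 comes from C5–C6 bond formation between cyclobutenedione 3 (from dimethyl squarate) and the alkyllithium of iodide 8, whose C7 centre is set by Evans alkylation.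
4. Iodide 27 comes from geranyl acetate (C12–C17): terminal alkene cleavage, alkyne homologation and methylation (C11 and its methyl), copper-catalysed coupling with the (furan-3-yl)methyl Grignard reagent (C17–C18), then hydrozirconation–iodination.
5. Ring order: the cyclobutene and furan rings are bought; the only ring made is the lactone (step 6), before the furan and polyene are attached because the oxidant would not spare them.

Key step: step 6

Remark: salts that are only protonated on aqueous work-up (lithium alkoxides, the lithium tetronate of step 16) are not numbered separately; 10 is carried as the mixture of carbinol epimers because that carbon becomes trigonal in step 6.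

**Route**

Step 1
Reactants: 1 dimethyl squarate
Product: 3 3-methoxy-4-methylcyclobut-3-ene-1,2-dione, via lithium cyclobutenolate 2 (not isolated)
Conditions: MeLi, THF, −78 °C; then (CF3CO)2O, −78 °C; aq NaHCO3
Reagents that add atoms: methyllithium, [Li]C
Why: 1,2-addition of the organolithium to one squarate carbonyl, then trifluoroacetylation, ionisation and loss of methyl trifluoroacetate (the Moore sequence to 3-alkyl-4-alkoxycyclobutenediones) should transpose the carbonyl and leave methyl on the ring.

Step 2
Reactants: 4 (4R)-4-benzyl-3-propanoyl-1,3-oxazolidin-2-one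
Product: 6 (4R)-4-benzyl-3-[(2S)-2-methylpent-4-enoyl]-1,3-oxazolidin-2-one, via sodium Z-enolate 5 (not isolated)
Conditions: NaN(SiMe3)2, THF, −78 °C; allyl iodide, −78 → −45 °C
Reagents that add atoms: allyl iodide (3-iodoprop-1-ene), C=CCI
Why: Evans asymmetric alkylation, in which the chelated Z-enolate is allylated on the face opposite the benzyl group, which sets the 2S centre (the later C7).

Step 3
Reactants: 6 (4R)-4-benzyl-3-[(2S)-2-methylpent-4-enoyl]-1,3-oxazolidin-2-one
Product: 7 (2S)-2-methylpent-4-en-1-ol
Conditions: LiBH4, MeOH (1 equiv), Et2O, 0 °C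
Reagents that add atoms: none
Why: reductive cleavage of the N-acyl oxazolidinone by hydride attack at the exocyclic carbonyl should release the primary alcohol without enolisation of the α-centre.

Step 4
Reactants: 7 (2S)-2-methylpent-4-en-1-ol
Product: 8 (4S)-5-iodo-4-methylpent-1-ene
Conditions: I2, PPh3, imidazole, CH2Cl2, 0 °C → rt
Reagents that add atoms: iodine, II
Why: Appel-type iodination through the alkoxyphosphonium ion is an SN2 displacement at the primary carbon and leaves the adjacent stereocentre untouched.

Step 5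
Reactants: 8 (4S)-5-iodo-4-methylpent-1-ene; 3 3-methoxy-4-methylcyclobut-3-ene-1,2-dione
Product: 10 4-hydroxy-3-methoxy-2-methyl-4-[(2S)-2-methylpent-4-en-1-yl]cyclobut-2-en-1-one, via alkyllithium 9 (not isolated)
Conditions: 8, t-BuLi (2.0 equiv), Et2O/pentane, −78 °C; then added to 3, THF, −78 °C; aq NH4Cl
Reagents that add atoms: none
Why: lithium–iodine exchange gives a primary alkyllithium that has no favourable cyclisation onto the alkene (it would form a four-membered ring), and its 1,2-addition should go to the ketone-like carbonyl next to the methoxy-bearing carbon because the other carbonyl is a deactivated vinylogous ester; the new carbinol centre forms without control, which is of no consequence.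

Step 6
Reactants: 10 4-hydroxy-3-methoxy-2-methyl-4-[(2S)-2-methylpent-4-en-1-yl]cyclobut-2-en-1-one
Product: 12 (5Z)-4-methoxy-3-methyl-5-[(2S)-2-methylpent-4-en-1-ylidene]furan-2(5H)-one, via 5-acetoxyfuranone 11 (not isolated)
Conditions: Pb(OAc)4 (1.2 equiv), toluene, rt; filter; then DBU, toluene, 0 °C
Reagents that add atoms: none
Why: Ligand exchange on tetravalent lead gives the lead alkoxide of 10, whose O–Pb bond breaks together with the strained C2–C5 ring bond (alkoxy β-scission) as divalent lead departs, leaving a C5 ketone and an acyl, ketene-like carbon C2 that the C5 carbonyl oxygen acylates, so the net change is a Criegee-type 1,2-acyl shift from carbon to electron-poor oxygen. The closest known reaction type is the Pb(OAc)4 oxidative rearrangement of squarate-derived 4-hydroxycyclobutenones to 5-acetoxy- and 5-ylidene-furan-2(5H)-ones. The lactone ring (O1, C2, C3, C4, C5) closes in a 5-exo mode by attack of the carbonyl oxygen on the digonal acyl carbon with the C2=O bond left outside the ring, and the furanone cation at C5 is captured by acetate (11) or loses H-6, DBU completing the loss of acetic acid. No stereocentre is created: the carbinol carbon becomes trigonal, and C7 should stay intact because only H-6 is adjacent to the cationic or acetoxylated C5. The step needs the Me-on-C3, OMe-on-C4 regiochemistry, which the vinylogous ester pattern of the ring fixes; Z geometry at C5=C6, favoured because the E isomer would press the C7 substituent against the C4 methoxy group; and chemoselectivity over the terminal alkene, which is inert to Pb(OAc)4 at room temperature and too remote to trap the acyl intermediate.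

Step 7
Reactants: 13 furan-3-ylmethanol
Product: 14 3-(chloromethyl)furan
Conditions: MsCl, LiCl, 2,4,6-collidine, DMF, 0 °C
Reagents that add atoms: lithium chloride, [Li+].[Cl-]
Why: Collington–Meyers chlorination, in which the mesylate formed in situ is displaced by chloride (SN2) under buffered, non-acidic conditions that spare the furan.

Step 8
Reactants: 15 geranyl acetate
Product: 16 (2E)-5-(3,3-dimethyloxiran-2-yl)-3-methylpent-2-en-1-yl acetate
Conditions: mCPBA, NaHCO3, CH2Cl2, 0 °C
Reagents that add atoms: 3-chloroperoxybenzoic acid, OOC(=O)c1cccc(Cl)c1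
Why: Prilezhaev epoxidation should select the remote trisubstituted alkene, which is more electron-rich than the alkene carrying the allylic acetate.

Step 9
Reactants: 16 (2E)-5-(3,3-dimethyloxiran-2-yl)-3-methylpent-2-en-1-yl acetate
Product: 18 (2E)-3-methyl-6-oxohex-2-en-1-yl acetate, via glycol 17 (not isolated)
Conditions: H5IO6, THF/H2O, 0 °C → rt
Reagents that add atoms: none
Why: aqueous periodic acid hydrolyses the trisubstituted epoxide to the glycol by water attack at the tertiary carbon and cleaves it (Malaprade glycol cleavage), so the aldehyde keeps the epoxide oxygen while the allylic acetate and its alkene stay untouched.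

Step 10
Reactants: 18 (2E)-3-methyl-6-oxohex-2-en-1-yl acetate
Product: 20 (2E)-3-methylhept-2-en-6-yn-1-ol, via enyne acetate 19 (not isolated)
Conditions: dimethyl (1-diazo-2-oxopropyl)phosphonate, K2CO3 (3 equiv), MeOH, 0 °C → rt
Reagents that add atoms: dimethyl (1-diazo-2-oxopropyl)phosphonate, COP(=O)(OC)C(=[N+]=[N-])C(C)=O
Why: Seyferth–Gilbert homologation in its Ohira–Bestmann form converts the enolisable aldehyde into the terminal alkyne, and the same K2CO3/MeOH medium should remove the acetate by transesterification.

Step 11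
Reactants: 20 (2E)-3-methylhept-2-en-6-yn-1-ol
Product: 22 (2E)-3-methyloct-2-en-6-yn-1-ol, via dilithiated enynol 21 (not isolated)
Conditions: n-BuLi (2.1 equiv), THF, −78 → 0 °C; MeI (1.0 equiv), −78 °C → rt
Reagents that add atoms: iodomethane, CI
Why: acetylide alkylation, in which the carbanion of the O,C-dianion is a far better nucleophile towards MeI in THF than the aggregated lithium alkoxide, so C-methylation should prevail.

Step 12
Reactants: 22 (2E)-3-methyloct-2-en-6-yn-1-ol
Product: 23 (2E)-1-chloro-3-methyloct-2-en-6-yne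
Conditions: MsCl, LiCl, 2,4,6-collidine, DMF, 0 °C
Reagents that add atoms: lithium chloride, [Li+].[Cl-]
Why: Collington–Meyers allylic chlorination is a direct SN2 displacement of the primary allylic mesylate and should give no allylic transposition or loss of E geometry.

Step 13
Reactants: 14 3-(chloromethyl)furan; 23 (2E)-1-chloro-3-methyloct-2-en-6-yne
Product: 25 3-[(3E)-4-methylnon-3-en-7-yn-1-yl]furan, via furylmethyl Grignard reagent 24 (not isolated)
Conditions: 14, Mg, THF, rt (slow addition); then 23, Li2CuCl4 (3 mol %), THF, −10 → 0 °C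
Reagents that add atoms: none
Why: copper-catalysed Grignard cross-coupling of the Kochi type attacks the primary allylic chloride at its α-carbon with retention of the E alkene, and the internal alkyne has no acidic hydrogen to quench the reagent.

Step 14
Reactants: 25 3-[(3E)-4-methylnon-3-en-7-yn-1-yl]furan
Product: 27 3-[(3E,7E)-8-iodo-4-methylnona-3,7-dien-1-yl]furan, via alkenylzirconocene chloride 26 (not isolated)
Conditions: Cp2Zr(H)Cl (2.5 equiv), THF, 50 °C; then I2, THF, 0 °C
Reagents that add atoms: iodine, II
Why: Schwartz hydrozirconation adds H and Zr syn, excess reagent with warming equilibrates the alkenylzirconium regioisomers towards zirconium on the less hindered methyl-bearing carbon, and iodinolysis with retention should give the E iodide while the trisubstituted alkene and the furan do not react.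

Step 15
Reactants: 12 (5Z)-4-methoxy-3-methyl-5-[(2S)-2-methylpent-4-en-1-ylidene]furan-2(5H)-one; 27 3-[(3E,7E)-8-iodo-4-methylnona-3,7-dien-1-yl]furan
Product: 29 (5Z)-5-[(2S,6E,10E)-13-(furan-3-yl)-2,6,10-trimethyltrideca-6,10-dien-1-ylidene]-4-methoxy-3-methylfuran-2(5H)-one, via B-alkyl-9-BBN borane 28 (not isolated)
Conditions: 12, 9-BBN, THF, 0 °C → rt; then 27, PdCl2(dppf) (5 mol %), AsPh3, Cs2CO3, DMF/THF/H2O, rt
Reagents that add atoms: none
Why: B-alkyl Suzuki–Miyaura coupling, in which 9-BBN hydroborates only the monosubstituted alkene at its terminus and the sp3–sp2 coupling proceeds with retention of the alkenyl iodide geometry under a mild base at room temperature that should spare the lactone and C7.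

Step 16
Reactants: 29 (5Z)-5-[(2S,6E,10E)-13-(furan-3-yl)-2,6,10-trimethyltrideca-6,10-dien-1-ylidene]-4-methoxy-3-methylfuran-2(5H)-one
Product: 30 variabilin
Conditions: LiCl, DMF, 90 °C; then 1 M HCl (work-up)
Reagents that add atoms: none
Why: Krapcho-like SN2 O-demethylation, in which chloride attacks the methyl group of the vinylogous carbonate and the stabilised tetronate is the leaving group, so no bond at C7 or at the alkenes is touched.

**Compound list**

1 | dimethyl squarate (3,4-dimethoxycyclobut-3-ene-1,2-dione) | COC1=C(OC)C(=O)C1=O | starting material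
2 | lithium 2,3-dimethoxy-1-methyl-4-oxocyclobut-2-en-1-olate | [Li+].CC1([O-])C(OC)=C(OC)C1=O | intermediate
3 | 3-methoxy-4-methylcyclobut-3-ene-1,2-dione | COC1=C(C)C(=O)C1=O | intermediate
4 | (4R)-4-benzyl-3-propanoyl-1,3-oxazolidin-2-one | CCC(=O)N1[C@H](Cc2ccccc2)COC1=O | starting material
5 | sodium (Z)-enolate of 4 | [Na+].C/C=C(\[O-])N1[C@H](Cc2ccccc2)COC1=O | intermediate
6 | (4R)-4-benzyl-3-[(2S)-2-methylpent-4-enoyl]-1,3-oxazolidin-2-one | C=CC[C@H](C)C(=O)N1[C@H](Cc2ccccc2)COC1=O | intermediate
7 | (2S)-2-methylpent-4-en-1-ol | C=CC[C@H](C)CO | intermediate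
8 | (4S)-5-iodo-4-methylpent-1-ene | C=CC[C@H](C)CI | intermediate
9 | [(2R)-2-methylpent-4-en-1-yl]lithium (same spatial arrangement as 8; the descriptor changes only because CH2Li ranks below allyl) | C=CC[C@H](C)C[Li] | intermediate
10 | 4-hydroxy-3-methoxy-2-methyl-4-[(2S)-2-methylpent-4-en-1-yl]cyclobut-2-en-1-one (both carbinol epimers) | COC1=C(C)C(=O)C1(O)C[C@@H](C)CC=C | intermediate
11 | 3-methoxy-4-methyl-2-[(2S)-2-methylpent-4-en-1-yl]-5-oxo-2,5-dihydrofuran-2-yl acetate | CC1=C(OC)C(C[C@@H](C)CC=C)(OC(C)=O)OC1=O | intermediate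
12 | (5Z)-4-methoxy-3-methyl-5-[(2S)-2-methylpent-4-en-1-ylidene]furan-2(5H)-one | CC1=C(OC)/C(=C/[C@@H](C)CC=C)OC1=O | intermediate
13 | furan-3-ylmethanol | OCc1ccoc1 | starting material
14 | 3-(chloromethyl)furan | ClCc1ccoc1 | intermediate
15 | geranyl acetate ((2E)-3,7-dimethylocta-2,6-dien-1-yl acetate) | CC(C)=CCC/C(C)=C/COC(C)=O | starting material
16 | (2E)-5-(3,3-dimethyloxiran-2-yl)-3-methylpent-2-en-1-yl acetate (racemic) | CC1(C)OC1CC/C(C)=C/COC(C)=O | intermediate
17 | (2E)-6,7-dihydroxy-3,7-dimethyloct-2-en-1-yl acetate (racemic) | CC(C)(O)C(O)CC/C(C)=C/COC(C)=O | intermediate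
18 | (2E)-3-methyl-6-oxohex-2-en-1-yl acetate | O=CCC/C(C)=C/COC(C)=O | intermediate
19 | (2E)-3-methylhept-2-en-6-yn-1-yl acetate | C#CCC/C(C)=C/COC(C)=O | intermediate
20 | (2E)-3-methylhept-2-en-6-yn-1-ol | C#CCC/C(C)=C/CO | intermediate
21 | lithium (2E)-7-lithio-3-methylhept-2-en-6-yn-1-olate | [Li]C#CCC/C(C)=C/CO[Li] | intermediate
22 | (2E)-3-methyloct-2-en-6-yn-1-ol | CC#CCC/C(C)=C/CO | intermediate
23 | (2E)-1-chloro-3-methyloct-2-en-6-yne | CC#CCC/C(C)=C/CCl | intermediate
24 | (furan-3-ylmethyl)magnesium chloride | Cl[Mg]Cc1ccoc1 | intermediate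
25 | 3-[(3E)-4-methylnon-3-en-7-yn-1-yl]furan | CC#CCC/C(C)=C/CCc1ccoc1 | intermediate
26 | chlorobis(cyclopentadienyl)[(2E,6E)-9-(furan-3-yl)-6-methylnona-2,6-dien-2-yl]zirconium | C/C(=C\CC/C(C)=C/CCc1ccoc1)[Zr](Cl)(C1C=CC=C1)C1C=CC=C1 | intermediate
27 | 3-[(3E,7E)-8-iodo-4-methylnona-3,7-dien-1-yl]furan | C/C(I)=C\CC/C(C)=C/CCc1ccoc1 | intermediate
28 | (5Z)-5-[(2S)-5-(9-borabicyclo[3.3.1]nonan-9-yl)-2-methylpentylidene]-4-methoxy-3-methylfuran-2(5H)-one | CC1=C(OC)/C(=C/[C@@H](C)CCCB2C3CCCC2CCC3)OC1=O | intermediate
29 | (5Z)-5-[(2S,6E,10E)-13-(furan-3-yl)-2,6,10-trimethyltrideca-6,10-dien-1-ylidene]-4-methoxy-3-methylfuran-2(5H)-one (O-methylvariabilin) | CC1=C(OC)/C(=C/[C@@H](C)CCC/C(C)=C/CC/C(C)=C/CCc2ccoc2)OC1=O | intermediate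
30 | variabilin, (5Z)-5-[(2S,6E,10E)-13-(furan-3-yl)-2,6,10-trimethyltrideca-6,10-dien-1-ylidene]-4-hydroxy-3-methylfuran-2(5H)-one | CC1=C(O)/C(=C/[C@@H](C)CCC/C(C)=C/CC/C(C)=C/CCc2ccoc2)OC1=O | target

**Step count**

Total steps: 16. Longest linear sequence: 9 steps (geranyl acetate 15 to 30 through steps 8–16).

**Steps most likely to fail**

Step 6 (oxidative ring expansion). Possible failures:
- the oxygen-centred intermediate abstracts the allylic C8 hydrogen instead of cleaving the ring;
- loss of acetic acid from 11 is incomplete or gives E/Z mixtures;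
- DBU epimerises C7 by vinylogous deprotonation.

Fallback, setting out from 7 and returning at 12: alcohol 7 is oxidised with Dess–Martin periodinane (CH2Cl2, NaHCO3, 0 °C) to (2S)-2-methylpent-4-enal F1, used at once to limit α-epimerisation. Purchased 3-methyltetronic acid is O-methylated (Me2SO4, K2CO3, acetone) to 4-methoxy-3-methylfuran-2(5H)-one F2. Its C5 lithium enolate (LiN(i-Pr)2, THF, −78 °C) adds to F1 in an aldol reaction to give 5-[(2S)-1-hydroxy-2-methylpent-4-en-1-yl]-4-methoxy-3-methylfuran-2(5H)-one F3 as a diastereomer mixture. Mesylation (MsCl, Et3N, CH2Cl2, 0 °C) gives (2S)-1-(3-methoxy-4-methyl-5-oxo-2,5-dihydrofuran-2-yl)-2-methylpent-4-en-1-yl methanesulfonate F4, and DBU then eliminates by an E1cB path through the C5 enolate to the thermodynamically preferred Z ylidene 12.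

Step 15 (hydroboration and Suzuki coupling). Possible failures:
- slow transmetallation at the α-methyl-substituted alkenyl iodide lets protodeboronation and β-hydride elimination of the alkylpalladium compete;
- aqueous base opens the ylidene lactone.

Fallback, setting out from 12 and returning at 29: hydroboration of 12 with 9-BBN and oxidation with NaBO3·4H2O gives (5Z)-5-[(2S)-5-hydroxy-2-methylpentylidene]-4-methoxy-3-methylfuran-2(5H)-one F5. Iodination (I2, PPh3, imidazole) gives (5Z)-5-[(2S)-5-iodo-2-methylpentylidene]-4-methoxy-3-methylfuran-2(5H)-one F6. Zinc insertion (Zn dust, LiCl, THF, 40 °C) gives the alkylzinc iodide, iodo[(4S,5Z)-5-(3-methoxy-4-methyl-5-oxofuran-2(5H)-ylidene)-4-methylpentyl]zinc F7, which is joined to 27 by a base-free Negishi coupling (PdCl2(dppf), THF/DMA, rt → 40 °C) to give 29.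

Step 16 (O-demethylation). Possible failures:
- the SN2 demethylation is slow, and prolonged heating isomerises the Z ylidene or degrades the furan and polyene.

Fallback, setting out from 12 and returning at 30: the demethylation is moved ahead of the coupling, onto the small lactone that tolerates forcing conditions. LiCl in DMF at 100 °C with acidic work-up converts 12 into (5Z)-4-hydroxy-3-methyl-5-[(2S)-2-methylpent-4-en-1-ylidene]furan-2(5H)-one F8. Excess 9-BBN (2.5 equiv, THF) first consumes the acidic hydroxyl as a B–O bond and then hydroborates the terminal alkene, giving the O,C-bis(9-borabicyclo[3.3.1]nonan-9-yl) derivative F9. Suzuki coupling with 27 (PdCl2(dppf), AsPh3, excess Cs2CO3, DMF/H2O, rt), in which the aqueous base hydrolyses the B–O bond and the tetronate couples as its caesium salt, followed by acidification, gives 30 directly.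

**Further compounds**

F1 | step 6 | (2S)-2-methylpent-4-enal | C=CC[C@H](C)C=O
F2 | step 6 | 4-methoxy-3-methylfuran-2(5H)-one | COC1=C(C)C(=O)OC1
F3 | step 6 | 5-[(2S)-1-hydroxy-2-methylpent-4-en-1-yl]-4-methoxy-3-methylfuran-2(5H)-one (diastereomer mixture) | CC1=C(OC)C(C(O)[C@@H](C)CC=C)OC1=O
F4 | step 6 | (2S)-1-(3-methoxy-4-methyl-5-oxo-2,5-dihydrofuran-2-yl)-2-methylpent-4-en-1-yl methanesulfonate | CC1=C(OC)C(C(OS(C)(=O)=O)[C@@H](C)CC=C)OC1=O
F5 | step 15 | (5Z)-5-[(2S)-5-hydroxy-2-methylpentylidene]-4-methoxy-3-methylfuran-2(5H)-one | CC1=C(OC)/C(=C/[C@@H](C)CCCO)OC1=O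
F6 | step 15 | (5Z)-5-[(2S)-5-iodo-2-methylpentylidene]-4-methoxy-3-methylfuran-2(5H)-one | CC1=C(OC)/C(=C/[C@@H](C)CCCI)OC1=O
F7 | step 15 | iodo[(4S,5Z)-5-(3-methoxy-4-methyl-5-oxofuran-2(5H)-ylidene)-4-methylpentyl]zinc | CC1=C(OC)/C(=C/[C@@H](C)CCC[Zn]I)OC1=O
F8 | step 16 | (5Z)-4-hydroxy-3-methyl-5-[(2S)-2-methylpent-4-en-1-ylidene]furan-2(5H)-one | CC1=C(O)/C(=C/[C@@H](C)CC=C)OC1=O
F9 | step 16 | (5Z)-4-(9-borabicyclo[3.3.1]nonan-9-yloxy)-5-[(2S)-5-(9-borabicyclo[3.3.1]nonan-9-yl)-2-methylpentylidene]-3-methylfuran-2(5H)-one | CC1=C(OB2C3CCCC2CCC3)/C(=C/[C@@H](C)CCCB2C3CCCC2CCC3)OC1=O
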